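All runs are calculated with constants of no real substance.

Late in the earlier runs, at 2.50 min, L answers weakly to J: raising J from 0.049 M in theta to 0.12 M in delta, a factor of 2.45, lifts L from 23.5% to 26.5% of the G charged.

| flask | G | J | Q | remark | time |
|---|---|---|---|---|---|
| theta | 0.064 M | 0.049 M | 1.6 mM | run made earlier |  |
| beta | 0.064 M | 0.083 M | 1.6 mM | run made earlier |  |
| delta | 0.064 M | 0.12 M | 1.6 mM | run made earlier |  |
| violet | 0.064 M | 0.0400 M | 1.6 mM |  | 2.5 min |
| ochre | 0.064 M | 0.0800 M | 1.6 mM |  | 2.5 min |
| green | 0.064 M | 0.150 M | 1.6 mM |  | 2.5 min |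

| run | time / min | L / % | G / % |
|---|---|---|---|
| theta | 0.200 | 1.7 | 96.3 |
| theta | 0.417 | 7.1 | 93.7 |
| theta | 0.667 | 6.9 | 91.4 |
| theta | 1.33 | 16.4 | 84.0 |
| theta | 2.50 | 23.5 | 74.5 |
| beta | 0.500 | 6.8 | 90.4 |
| beta | 1.00 | 12.8 | 87.6 |
| beta | 1.50 | 17.5 | 80.6 |
| beta | 2.00 | 24.0 | 74.6 |
| beta | 2.50 | 25.7 | 72.1 |
| delta | 0.500 | 4.5 | 91.3 |
| delta | 1.00 | 11.2 | 88.2 |
| delta | 1.50 | 18.9 | 81.0 |
| delta | 2.00 | 24.0 | 75.7 |
| delta | 2.50 | 26.5 | 72.4 |

(each reading ± 1 percentage point)

- what may be going on: J + Q -> X; G + X <-> D; D <-> E; E <-> Q + L; X -> Z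
- "hardly changes" means that all values lie within two and a half points (for a concentration: within two and a half percent of the largest)

- amount of L at the end, in percent of the G charged for violet, ochre, green, in this order
- the shape of the row from first to last (rises, then falls / hardly changes / rises all the way / falls, then rises / falls all the way)

In the first instants, at 0.200 min in theta, G has lost 3.70% while L stands at 1.7%, a gap of 2 percentage points that, within the scatter, fits the catalyst holding G as D and E, its charge being 2.50% of the G. In the middle, beta makes L steadily, 12.8% at 1.00 min and 24.0% at 2.00 min, and on the scheme offered each round takes one J through J + Q -> X and hands Q back with L, so Q has to wait for J. Towards the end beta adds 1.7 points over the last 0.500 min, less than the 6.8% of its first 0.500 min, and X -> Z stands ready to remove catalyst.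

If the step with J and the rest of the round run in series, the rate, and roughly L at a fixed time, follows J/(K + J) under a ceiling Lm for that reading time, with K a concentration of J. The theta and delta readings give, with their scatter, K = 11.6 mM and Lm = 29.1%. K is thus the half-J, the J that brings L to half of Lm, which the field calls a half-saturation constant. The same K gives the idle share σ = K/(K + J), the part of the working catalyst waiting as Q. Beta, which was not used, comes out at 25.5% against its reading of 25.7%. This reckoning gives 22.5%, 25.4% and 27.0% for violet, ochre and green. The forecast, made from these runs, states 22.5%, 25.4% and 27%, a row that rises all the way: “Nothing in the scheme makes high J harmful, so no maximum is expected.”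

The flasks give 23.5%, 27.0% and 28.7%, so the row rises all the way.

    J + Q → X (k = 9.30 M⁻¹ s⁻¹)
    G + X ⇌ D (K = 12.0 M⁻¹, k = 10.0 M⁻¹ s⁻¹)
    D ⇌ E (K = 2.20, k = 0.510 s⁻¹)
    E ⇌ Q + L (K = 0.170 M, k = 0.660 s⁻¹)
    X → Z (k = 0.00410 s⁻¹)

At 1.25 min, with J at 76.0% of its charge, σ for violet is 27.6%, and the flask holds 25.6% of the catalyst outside Z as Q; for green, with J at 92.1%, σ is 7.74% against 7.07%. Part of what keeps green at 28.7% is the falling back of D to G + X, acting together with the early reading: without that falling back green reaches 47.0%, and read at 25.0 min it stands at 69.1%.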